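**Plan**
- Retrosynthesis: the O-benzyl group and the C3 hydroxymethyl group are traced back to a trans 3-carboxylic acid, the O1–C2 bond of the dihydrofuran ring is cut next, and last the C3–C3a and C3–C2 bonds are cut together.
- Enabling feature: C3 is bonded to C3a of ring A, to the hydroxymethyl carbon and to C2 (which carries ring B and O1). C3 can therefore be the carbene carbon of a diazoacetate, placed between a ring A aryl–rhodium bond and the aldehyde carbon that becomes C2.
- Forward: ring A is brominated next to its phenol, protected and borylated. Boronate, diazoacetate and O-benzylsyringaldehyde are joined in one open-chain step. Acid then closes the dihydrofuran ring (the only ring made), the C3 acid is reduced and the benzyl group is removed.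
- Stereochemistry: C3 comes from a chiral diene on rhodium in the three-component union. C2 is set in the acid closure, under thermodynamic control, trans to C3.

Key step: step 5

Remark: the sense of induction of the diene ligand in step 5 cannot be read from precedent; the ligand enantiomer is chosen to deliver (2S,3S)-9 once the first run shows the sense.

**Step 1**
Reactants: 1 methyl 3-(4-hydroxy-3-methoxyphenyl)propanoate
Product: 2 methyl 3-(3-bromo-4-hydroxy-5-methoxyphenyl)propanoate
Conditions: NBS, i-Pr2NH (cat.), CH2Cl2, 0 °C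
Reagents that add atoms: N-bromosuccinimide, O=C1CCC(=O)N1Br
Why: Electrophilic aromatic bromination, in which the free phenol directs to its only open ortho position (para is held by the chain) and the amine-mediated NBS protocol favours ortho delivery.

**Step 2**
Reactants: 2 methyl 3-(3-bromo-4-hydroxy-5-methoxyphenyl)propanoate
Product: 3 methyl 3-[3-bromo-5-methoxy-4-(methoxymethoxy)phenyl]propanoate
Conditions: MOMCl, i-Pr2NEt, CH2Cl2, 0 °C to rt
Reagents that add atoms: chloromethyl methyl ether, COCCl
Why: O-alkylation of the phenol to its methoxymethyl ether, which removes the acidic proton before the rhodium step and is later lost under the acid that closes the ring.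

**Step 3**
Reactants: 3 methyl 3-[3-bromo-5-methoxy-4-(methoxymethoxy)phenyl]propanoate
Product: 4 methyl 3-[3-(5,5-dimethyl-1,3,2-dioxaborinan-2-yl)-5-methoxy-4-(methoxymethoxy)phenyl]propanoate
Conditions: bis(neopentyl glycolato)diboron, PdCl2(dppf) (3 mol %), KOAc, 1,4-dioxane, 80 °C
Reagents that add atoms: bis(neopentyl glycolato)diboron, CC1(C)COB(OC1)B1OCC(C)(C)CO1
Why: Miyaura borylation (oxidative addition to zerovalent palladium, acetate-assisted boryl transfer, reductive elimination), whose weak base spares the methyl ester and which gives directly the proton-free neopentyl glycol boronate wanted for step 5.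

**Step 4**
Reactants: 5 syringaldehyde (4-hydroxy-3,5-dimethoxybenzaldehyde)
Product: 6 4-(benzyloxy)-3,5-dimethoxybenzaldehyde
Conditions: BnBr, K2CO3, DMF, rt
Reagents that add atoms: benzyl bromide, BrCc1ccccc1
Why: Williamson etherification of the acidic para-formyl phenol, which masks the only protic group of the aldehyde component with a group that survives CF3CO2H and borane.

**Step 5**
Reactants: 4 methyl 3-[3-(5,5-dimethyl-1,3,2-dioxaborinan-2-yl)-5-methoxy-4-(methoxymethoxy)phenyl]propanoate; 7 tert-butyl diazoacetate; 6 4-(benzyloxy)-3,5-dimethoxybenzaldehyde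
Product: 9 tert-butyl (2S,3S)-3-[4-(benzyloxy)-3,5-dimethoxyphenyl]-3-hydroxy-2-[3-methoxy-5-(3-methoxy-3-oxopropyl)-2-(methoxymethoxy)phenyl]propanoate, via boronate-capped aldolate 8 (not isolated)
Conditions: [RhCl(C2H4)2]2 (2.5 mol %), 2,5-diphenylbicyclo[2.2.2]octa-2,5-diene (6 mol %, one enantiomer, of the handedness that gives 9), KOt-Bu (10 mol %), 4 Å MS, toluene, 25 °C, 7 added over 6 h by syringe pump; then aq. NH4Cl
Reagents that add atoms: none
Why: Proposed new method: the aryl group of 4 should pass from boron to the diene-ligated monovalent rhodium alkoxide, the aryl-rhodium species should take up 7 as a carbene with loss of N2, and 1,2-migration of the aryl group to the carbene carbon should give a rhodium enolate (oxa-π-allyl) without β-hydrogens that adds to 6 through a closed six-membered transition state, after which the rhodium aldolate is handed to boron by the next molecule of 4 (giving 8 and a new aryl-rhodium species) and aqueous work-up hydrolyses the O–B bond to 9. The closest known reaction types are the couplings of arylboron reagents with diazoesters under monovalent rhodium catalysis in which the rhodium enolate is intercepted by a carbon electrophile instead of a proton, and the rhodium enolate aldol additions that follow conjugate arylation or hydrometalation of acrylates and enones. No ring is closed; the step makes C3a–C3 and C3–C2 of the later dihydrobenzofuran in one operation. The configuration at C3 (the ester α-carbon) is set by the C2-symmetric diene, which shields one face of the rhodium-bound enolate, while the carbinol centre follows from the chair-like aldol transition state (syn expected) and is not critical, because step 6 re-forms it through a benzylic cation. The step needs the aryl-rhodium species to take the carbene faster than it adds to the aldehyde, and the enolate to be caught by the aldehyde and not by a proton or a second carbene; this is meant to be secured by the electron-rich, weakly electrophilic aldehyde 6, the boronic ester with molecular sieves in place of a boronic acid (no B–OH protons), the lack of β-hydrogens in the enolate and the slow addition of 7. The precatalyst carries only ethylene, so the chiral diene is the sole diene on rhodium.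

**Step 6**
Reactants: 9 tert-butyl (2S,3S)-3-[4-(benzyloxy)-3,5-dimethoxyphenyl]-3-hydroxy-2-[3-methoxy-5-(3-methoxy-3-oxopropyl)-2-(methoxymethoxy)phenyl]propanoate
Product: 11 (2S,3S)-2-[4-(benzyloxy)-3,5-dimethoxyphenyl]-7-methoxy-5-(3-methoxy-3-oxopropyl)-2,3-dihydro-1-benzofuran-3-carboxylic acid (trans), via trans tert-butyl ester 10 (not isolated)
Conditions: CF3CO2H/CH2Cl2 (1:4), 0 °C to rt
Reagents that add atoms: none
Why: Acid-mediated SN1 cyclodehydration followed by tert-butyl ester acidolysis: the carbinol ionizes to a benzylic cation stabilized by ring B, the ring A oxygen captures it in a five-membered closure with loss of the methoxymethyl group to give 10, reversible re-ionization at C2 lets the aryl group settle trans to the C3 carboxyl (C3 is untouched, so both carbinol epimers converge), and the tert-butyl ester then falls to the acid while the methyl ester and the aryl benzyl ether withstand cold CF3CO2H.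

**Step 7**
Reactants: 11 (2S,3S)-2-[4-(benzyloxy)-3,5-dimethoxyphenyl]-7-methoxy-5-(3-methoxy-3-oxopropyl)-2,3-dihydro-1-benzofuran-3-carboxylic acid
Product: 12 methyl 3-[(2S,3R)-2-[4-(benzyloxy)-3,5-dimethoxyphenyl]-3-(hydroxymethyl)-7-methoxy-2,3-dihydro-1-benzofuran-5-yl]propanoate
Conditions: BH3·SMe2, THF, 0 °C to rt; then MeOH
Reagents that add atoms: none
Why: Chemoselective borane reduction of a carboxylic acid, which proceeds through an acyloxyborane far faster than attack on the methyl ester and is neutral enough to leave C2 and C3 unchanged (the descriptor at C3 changes only because the priorities change).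

**Step 8**
Reactants: 12 methyl 3-[(2S,3R)-2-[4-(benzyloxy)-3,5-dimethoxyphenyl]-3-(hydroxymethyl)-7-methoxy-2,3-dihydro-1-benzofuran-5-yl]propanoate
Product: 13 methyl 3-[(2S,3R)-2-(4-hydroxy-3,5-dimethoxyphenyl)-3-(hydroxymethyl)-7-methoxy-2,3-dihydro-1-benzofuran-5-yl]propanoate (CNP0362206.1)
Conditions: H2 (1 atm), Pd/C (10 wt %), EtOAc, rt
Reagents that add atoms: none
Why: Catalytic hydrogenolysis of the primary O-benzyl aryl ether, which at 1 atm should be much faster than cleavage of the hindered secondary C2–O1 bond of the ring, so both stereocentres are kept.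

**Compound list**
1 | methyl 3-(4-hydroxy-3-methoxyphenyl)propanoate | COC(=O)CCc1ccc(O)c(OC)c1 | starting material
2 | methyl 3-(3-bromo-4-hydroxy-5-methoxyphenyl)propanoate | COC(=O)CCc1cc(Br)c(O)c(OC)c1 | intermediate
3 | methyl 3-[3-bromo-5-methoxy-4-(methoxymethoxy)phenyl]propanoate | COC(=O)CCc1cc(Br)c(OCOC)c(OC)c1 | intermediate
4 | methyl 3-[3-(5,5-dimethyl-1,3,2-dioxaborinan-2-yl)-5-methoxy-4-(methoxymethoxy)phenyl]propanoate | COC(=O)CCc1cc(OC)c(OCOC)c(c1)B1OCC(C)(C)CO1 | intermediate
5 | syringaldehyde (4-hydroxy-3,5-dimethoxybenzaldehyde) | COc1cc(C=O)cc(OC)c1O | starting material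
6 | 4-(benzyloxy)-3,5-dimethoxybenzaldehyde | COc1cc(C=O)cc(OC)c1OCc1ccccc1 | intermediate
7 | tert-butyl diazoacetate | [N-]=[N+]=CC(=O)OC(C)(C)C | starting material
8 | tert-butyl (2S,3S)-3-[4-(benzyloxy)-3,5-dimethoxyphenyl]-3-[(5,5-dimethyl-1,3,2-dioxaborinan-2-yl)oxy]-2-[3-methoxy-5-(3-methoxy-3-oxopropyl)-2-(methoxymethoxy)phenyl]propanoate | COC(=O)CCc1cc(OC)c(OCOC)c(c1)[C@H](C(=O)OC(C)(C)C)[C@H](OB1OCC(C)(C)CO1)c1cc(OC)c(OCc2ccccc2)c(OC)c1 | intermediate
9 | tert-butyl (2S,3S)-3-[4-(benzyloxy)-3,5-dimethoxyphenyl]-3-hydroxy-2-[3-methoxy-5-(3-methoxy-3-oxopropyl)-2-(methoxymethoxy)phenyl]propanoate | COC(=O)CCc1cc(OC)c(OCOC)c(c1)[C@H](C(=O)OC(C)(C)C)[C@H](O)c1cc(OC)c(OCc2ccccc2)c(OC)c1 | intermediate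
10 | tert-butyl (2S,3S)-2-[4-(benzyloxy)-3,5-dimethoxyphenyl]-7-methoxy-5-(3-methoxy-3-oxopropyl)-2,3-dihydro-1-benzofuran-3-carboxylate (trans) | COC(=O)CCc1cc(OC)c2c(c1)[C@H](C(=O)OC(C)(C)C)[C@@H](c1cc(OC)c(OCc3ccccc3)c(OC)c1)O2 | intermediate
11 | (2S,3S)-2-[4-(benzyloxy)-3,5-dimethoxyphenyl]-7-methoxy-5-(3-methoxy-3-oxopropyl)-2,3-dihydro-1-benzofuran-3-carboxylic acid (trans) | COC(=O)CCc1cc(OC)c2c(c1)[C@H](C(=O)O)[C@@H](c1cc(OC)c(OCc3ccccc3)c(OC)c1)O2 | intermediate
12 | methyl 3-[(2S,3R)-2-[4-(benzyloxy)-3,5-dimethoxyphenyl]-3-(hydroxymethyl)-7-methoxy-2,3-dihydro-1-benzofuran-5-yl]propanoate | COC(=O)CCc1cc(OC)c2c(c1)[C@H](CO)[C@@H](c1cc(OC)c(OCc3ccccc3)c(OC)c1)O2 | intermediate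
13 | methyl 3-[(2S,3R)-2-(4-hydroxy-3,5-dimethoxyphenyl)-3-(hydroxymethyl)-7-methoxy-2,3-dihydro-1-benzofuran-5-yl]propanoate | COC(=O)CCc1cc(OC)c2c(c1)[C@H](CO)[C@@H](c1cc(OC)c(O)c(OC)c1)O2 | target

**Count**
Total steps: 8. Longest linear sequence: 7 (steps 1, 2, 3, 5, 6, 7, 8); step 4 is a one-step side branch.

**Steps most likely to fail**

1. Step 5 (bears the label "Proposed new method:"). The rhodium enolate may be protonated to the arylacetate, the aryl-rhodium species may add directly to the aldehyde, the rhodium aldolate may lose hydride before boron takes it over, or the diene may not differentiate the enolate faces. The fallback uses known chemistry, sets out from 2 and 6 and returns at 10, making C3–C3a by palladium arylation and C3–C2 by enantioselective carbene C–H insertion.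
   - NaBH4 in MeOH reduces 6 to [4-(benzyloxy)-3,5-dimethoxyphenyl]methanol F1.
   - Mitsunobu etherification of phenol 2 with F1 (PPh3, DIAD, THF) gives methyl 3-[4-{[4-(benzyloxy)-3,5-dimethoxyphenyl]methoxy}-3-bromo-5-methoxyphenyl]propanoate F2.
   - Coupling of the aryl bromide with the Reformatsky reagent BrZnCH2CO2t-Bu (Pd2(dba)3, XPhos, THF, 60 °C) gives the tert-butyl arylacetate F3.
   - Diazo transfer (4-acetamidobenzenesulfonyl azide, DBU, MeCN), which touches only the more acidic arylacetate position, gives the tert-butyl aryldiazoacetate F4.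
   - Intramolecular insertion of the rhodium carbene into the O-benzylic C–H bond with dirhodium tetrakis[N-phthaloyl-(R)-tert-leucinate], Rh2(R-PTTL)4 (toluene, −60 °C; the mirror-image catalyst if the sense is opposite) gives the cis tert-butyl (2S,3R)-dihydrobenzofuran-3-carboxylate F5.
   - Epimerization at C3 (NaOMe, MeOH, rt) gives trans ester 10, which is taken to 11 with CF3CO2H as in step 6.

2. Step 6. Once the tert-butyl ester has been cleaved, renewed ionization at C2 can be followed by loss of CO2 or of the C3 proton (stilbene formation), and long exposure to acid can start to remove the benzyl group. The fallback sets out from 9, returns at 12, and never has the free acid in an ionizing medium.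
   - BF3·OEt2 (0.2 equiv, CH2Cl2, −40 to 0 °C) closes the ring and 10 is isolated.
   - SOCl2 (CH2Cl2, rt) converts the tert-butyl ester directly into (2S,3S)-2-[4-(benzyloxy)-3,5-dimethoxyphenyl]-7-methoxy-5-(3-methoxy-3-oxopropyl)-2,3-dihydro-1-benzofuran-3-carbonyl chloride F6, the methyl ester being inert.
   - NaBH4 (THF, −20 °C) reduces the acid chloride to 12.

3. Step 3. Protodebromination may compete in the palladium cycle on this electron-rich, ortho-alkoxy bromide, and the neopentyl glycol ester may hydrolyse on silica. The fallback sets out from 1 and returns at 4, replacing catalytic borylation by halogen–magnesium exchange.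
   - N-iodosuccinimide (cat. TsOH, MeCN) gives methyl 3-(4-hydroxy-3-iodo-5-methoxyphenyl)propanoate F7.
   - MOMCl and i-Pr2NEt give methyl 3-[3-iodo-5-methoxy-4-(methoxymethoxy)phenyl]propanoate F8.
   - Iodine–magnesium exchange (i-PrMgCl·LiCl, THF, −40 °C, where the ester is tolerated), B(OMe)3 quench and aqueous work-up give [3-methoxy-5-(3-methoxy-3-oxopropyl)-2-(methoxymethoxy)phenyl]boronic acid F9.
   - Condensation with neopentyl glycol (MgSO4, CH2Cl2) gives 4.

**Further compounds**
F1 | step 5 | [4-(benzyloxy)-3,5-dimethoxyphenyl]methanol | COc1cc(CO)cc(OC)c1OCc1ccccc1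
F2 | step 5 | methyl 3-[4-{[4-(benzyloxy)-3,5-dimethoxyphenyl]methoxy}-3-bromo-5-methoxyphenyl]propanoate | COC(=O)CCc1cc(Br)c(OCc2cc(OC)c(OCc3ccccc3)c(OC)c2)c(OC)c1
F3 | step 5 | tert-butyl 2-[2-{[4-(benzyloxy)-3,5-dimethoxyphenyl]methoxy}-3-methoxy-5-(3-methoxy-3-oxopropyl)phenyl]acetate | COC(=O)CCc1cc(CC(=O)OC(C)(C)C)c(OCc2cc(OC)c(OCc3ccccc3)c(OC)c2)c(OC)c1
F4 | step 5 | tert-butyl 2-[2-{[4-(benzyloxy)-3,5-dimethoxyphenyl]methoxy}-3-methoxy-5-(3-methoxy-3-oxopropyl)phenyl]-2-diazoacetate | COC(=O)CCc1cc(C(=[N+]=[N-])C(=O)OC(C)(C)C)c(OCc2cc(OC)c(OCc3ccccc3)c(OC)c2)c(OC)c1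
F5 | step 5 | tert-butyl (2S,3R)-2-[4-(benzyloxy)-3,5-dimethoxyphenyl]-7-methoxy-5-(3-methoxy-3-oxopropyl)-2,3-dihydro-1-benzofuran-3-carboxylate (cis) | COC(=O)CCc1cc(OC)c2c(c1)[C@@H](C(=O)OC(C)(C)C)[C@@H](c1cc(OC)c(OCc3ccccc3)c(OC)c1)O2
F6 | step 6 | (2S,3S)-2-[4-(benzyloxy)-3,5-dimethoxyphenyl]-7-methoxy-5-(3-methoxy-3-oxopropyl)-2,3-dihydro-1-benzofuran-3-carbonyl chloride | COC(=O)CCc1cc(OC)c2c(c1)[C@H](C(Cl)=O)[C@@H](c1cc(OC)c(OCc3ccccc3)c(OC)c1)O2
F7 | step 3 | methyl 3-(4-hydroxy-3-iodo-5-methoxyphenyl)propanoate | COC(=O)CCc1cc(I)c(O)c(OC)c1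
F8 | step 3 | methyl 3-[3-iodo-5-methoxy-4-(methoxymethoxy)phenyl]propanoate | COC(=O)CCc1cc(I)c(OCOC)c(OC)c1
F9 | step 3 | [3-methoxy-5-(3-methoxy-3-oxopropyl)-2-(methoxymethoxy)phenyl]boronic acid | COC(=O)CCc1cc(OC)c(OCOC)c(c1)B(O)O
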